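The cyclopentenone is disconnected at C11–C12 and C9–C10, between a two-carbon acrylate unit (C10–C11) and a C9–C8–C12 unit held as a 2-acyl γ-lactone. The key step exploits the 1,3-relationship of the C12 carbinol and the C9 ketone across C8 in the five-membered ring. SmI2 turns the C12 ketone into a ketyl that adds to allyl acrylate (umpolung union of C11 and C12), and the resulting samarium enolate closes onto the lactone carbonyl C9, opening the lactone and releasing O6. The precursor is a sugar-derived lactone (ring C9–C8–C7–C6–O) that carries C5–C7 from L-gulonolactone and fixes C8, which in turn steers C12.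

Key step: step 8

Remark: atoms carry prostanoid locants (C1 ester carbon, C8–C12 ring, C9 ketone, C12 carbinol); the target is read as (5S,6R,7R,8S,12R,14Z,17Z), and L-gulono-1,4-lactone, (3Z,6Z)-nona-3,6-dien-1-ol, methyl acrylate and allyl acrylate are taken as commercial.

Step 1
Reactants: 1 L-gulono-1,4-lactone
Product: 3 2,6-dibromo-2,6-dideoxy-L-idono-1,4-lactone, via O-acetylated dibromolactone 2 (not isolated)
Conditions: 33% HBr in AcOH, rt; then MeOH, rt
Reagents that add atoms: hydrogen bromide, Br
Why: Bromodeoxygenation of an aldonolactone in HBr–AcOH runs through 2,3- and 5,6-acetoxonium ions that bromide opens at C2 (inversion; this centre is erased in step 2) and at the primary C6, so the sugar C3, C4 and C5 centres that become C7, C6 and C5 of the target stay untouched, and methanol then strips the O-acetyl groups by transesterification.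

Step 2
Reactants: 3 2,6-dibromo-2,6-dideoxy-L-idono-1,4-lactone
Product: 4 6-bromo-2,6-dideoxy-L-xylo-hexono-1,4-lactone
Conditions: H2 (1 atm), palladium on carbon (Pd/C), Et3N (1 equiv), EtOAc, rt
Reagents that add atoms: none
Why: Catalytic hydrogenolysis in the presence of base cleaves the activated C–Br bond alpha to the lactone carbonyl far faster than the primary C–Br bond (chemoselective hydrodehalogenation), and no stereocentre is touched.

Step 3
Reactants: 4 6-bromo-2,6-dideoxy-L-xylo-hexono-1,4-lactone
Product: 5 6-bromo-2,6-dideoxy-3,5-O-isopropylidene-L-xylo-hexono-1,4-lactone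
Conditions: 2,2-dimethoxypropane, camphorsulfonic acid (cat.), acetone, rt
Reagents that add atoms: 2,2-dimethoxypropane, COC(C)(C)OC
Why: Acid-catalysed transacetalisation closes the six-membered 1,3-dioxane across the 3- and 5-hydroxyls, which sit cis on the xylo-configured lactone, and no stereocentre is touched.

Step 4
Reactants: 5 6-bromo-2,6-dideoxy-3,5-O-isopropylidene-L-xylo-hexono-1,4-lactone; 6 methyl acrylate
Product: 7 lactone ester (methyl 2,6,7,8-tetradeoxy-3,5-O-isopropylidene-L-xylo-nonar-9-oate 1,4-lactone)
Conditions: Bu3SnH (slow addition), AIBN (cat.), 6 (5 equiv), benzene, 80 °C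
Reagents that add atoms: none
Why: Giese reaction: the primary radical formed by bromine abstraction adds to the β-carbon of methyl acrylate and the adduct radical is reduced by Bu3SnH, which appends C3–C1 without touching a stereocentre.

Step 5
Reactants: 8 (3Z,6Z)-nona-3,6-dien-1-ol
Product: 9 (3Z,6Z)-nona-3,6-dienal
Conditions: Dess–Martin periodinane, NaHCO3, CH2Cl2, 0 °C; short silica plug, used at once
Reagents that add atoms: none
Why: Dess–Martin oxidation under buffered, non-enolising conditions should give the β,γ-unsaturated aldehyde without moving or isomerising the skipped (Z,Z)-diene, provided the crude product is used at once.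

Step 6
Reactants: 7 lactone ester; 9 (3Z,6Z)-nona-3,6-dienal
Product: 10 aldol adduct (7 carrying at C8, trans to O7, a 1-hydroxy-(3Z,6Z)-nona-3,6-dienyl group; both carbinol epimers)
Conditions: LiN(SiMe3)2, THF, −78 °C; then 9, −78 °C; aq. NH4Cl
Reagents that add atoms: none
Why: Aldol addition of the lactone lithium enolate (the lactone α-CH2 is more acidic than the methyl ester α-CH2) to the aldehyde takes place on the face trans to the C7 oxygen, which sets C8, while the carbinol centre is left uncontrolled because it is oxidised next.

Step 7
Reactants: 10 aldol adduct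
Product: 11 2-acyl lactone (7 carrying at C8 a (3Z,6Z)-nona-3,6-dienoyl group trans to O7)
Conditions: Dess–Martin periodinane, CH2Cl2, 0 °C to rt
Reagents that add atoms: none
Why: Dess–Martin oxidation of the β-hydroxy lactone gives the 2-acyl lactone, in which the now epimerisable C8 settles in the thermodynamically preferred arrangement with the acyl group trans to the C7 oxygen, the configuration of the target.

Step 8
Reactants: 11 2-acyl lactone; 12 allyl acrylate
Product: 14 allyl β-keto ester (cyclopentanone with C9 ketone, C10 CO2allyl, C12 tertiary OH and octadienyl chain, C8 on the 1,3-dioxane, free 6-OH), via ketyl-acrylate adduct 13 (not isolated)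
Conditions: SmI2 (2.5 equiv), 12 (1.5 equiv), THF, −78 to −20 °C, slow addition of 11; aq. NH4Cl
Reagents that add atoms: none
Why: Proposed new method: SmI2 reduces the chelated C12 ketone of 11 to a ketyl whose carbon adds to the β-carbon of allyl acrylate (C11–C12), a second electron turns the α-ester radical into a trivalent samarium enolate, and its carbon C10 attacks the samarium-activated lactone carbonyl C9 (C9–C10), the tetrahedral intermediate collapsing with loss of the C6 alkoxide to the enolate of β-keto ester 14. The closest known reaction types are the SmI2 ketyl–olefin coupling of β-keto esters with acrylates and the tandem ketyl–olefin cyclisation/Dieckmann condensation of samarium enolates; new here is the intermolecular radical addition followed by Claisen closure onto a lactone. The cyclopentanone closes by a 5-exo-trig Dieckmann-type acyl substitution. C12 is set by the six-membered samarium chelate between ketyl oxygen and lactone carbonyl, which exposes the face syn to H-8 and anti to the dioxane-fused lactone ring, so the new C11 bond lies trans to C7 and the hydroxyl cis to the C7 chain as in the target; C10 forms as an enolisable centre that is removed later. The step needs C-acylation to outrun protonation of the enolate, O-lactonisation and acrylate oligomerisation, which the proximity of the ester enolate to the chelated lactone carbonyl and the irreversible formation of the stabilised β-keto ester enolate should secure.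

Step 9
Reactants: 14 allyl β-keto ester
Product: 15 6-O-acetate of 14
Conditions: Ac2O (1.2 equiv), pyridine, CH2Cl2, 0 °C
Reagents that add atoms: acetic anhydride, CC(=O)OC(C)=O
Why: Pyridine-mediated acetylation acylates the secondary 6-OH but neither the tertiary 12-OH nor the hydrogen-bonded enol, which installs the first acetate of the target and blocks re-lactonisation by retro-Claisen cleavage in the next two steps.

Step 10
Reactants: 15 6-O-acetate
Product: 16 10-chloro β-keto ester (C10 epimers)
Conditions: N-chlorosuccinimide, CH2Cl2, 0 °C to rt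
Reagents that add atoms: N-chlorosuccinimide, O=C1CCC(=O)N1Cl
Why: Electrophilic α-chlorination of the enolised β-keto ester by N-chlorosuccinimide is much faster than any reaction of the isolated Z-alkenes and places chlorine on C10, whose configuration is irrelevant.

Step 11
Reactants: 16 10-chloro β-keto ester
Product: 17 chloro-enone (5,7-O-isopropylidene 6-O-acetyl analogue of the target)
Conditions: Pd(OAc)2 (10 mol %), 1,2-bis(diphenylphosphino)ethane (10 mol %), MeCN, 80 °C
Reagents that add atoms: none
Why: Tsuji decarboxylation–dehydrogenation: zerovalent palladium formed in situ ionises the allyl ester, loss of CO2 gives a palladium enolate at C10, and β-hydride elimination, possible only from C11, installs the C10=C11 double bond and releases propene.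

Step 12
Reactants: 17 chloro-enone
Product: 18 5,7-diol 6-acetate
Conditions: camphorsulfonic acid (cat.), MeOH, 0 °C to rt
Reagents that add atoms: none
Why: Acid-catalysed transacetalisation to methanol removes the isopropylidene acetal, and methanol as solvent keeps the freed 5-hydroxy ester from closing to a δ-lactone.

Step 13
Reactants: 18 5,7-diol 6-acetate
Product: 19 target CNP0277476.1
Conditions: Ac2O, pyridine, CH2Cl2, 0 °C
Reagents that add atoms: acetic anhydride, CC(=O)OC(C)=O
Why: Acetylation with Ac2O–pyridine without an acyl-transfer catalyst esterifies the two secondary hydroxyls and leaves the tertiary 12-OH free, and the low temperature should avoid base-induced loss of the 7-acetate.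

Compound list

1 | L-gulono-1,4-lactone | OC[C@H](O)[C@H]1OC(=O)[C@@H](O)[C@H]1O | starting material
2 | O-acetylated dibromolactone, drawn as 3,5-di-O-acetyl-2,6-dibromo-2,6-dideoxy-L-idono-1,4-lactone (not isolated) | BrC[C@H](OC(C)=O)[C@H]1OC(=O)[C@H](Br)[C@H]1OC(C)=O | intermediate
3 | 2,6-dibromo-2,6-dideoxy-L-idono-1,4-lactone | BrC[C@H](O)[C@H]1OC(=O)[C@H](Br)[C@H]1O | intermediate
4 | 6-bromo-2,6-dideoxy-L-xylo-hexono-1,4-lactone | BrC[C@H](O)[C@H]1OC(=O)C[C@H]1O | intermediate
5 | 6-bromo-2,6-dideoxy-3,5-O-isopropylidene-L-xylo-hexono-1,4-lactone | O=C1C[C@H]2OC(C)(C)O[C@@H](CBr)[C@H]2O1 | intermediate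
6 | methyl acrylate | C=CC(=O)OC | starting material
7 | lactone ester: γ-lactone (C9, C8, C7, C6, O) cis-fused to the 2,2-dimethyl-1,3-dioxane spanning O7 and O5, with (CH2)3CO2Me on C5 | O=C1C[C@H]2OC(C)(C)O[C@@H](CCCC(=O)OC)[C@H]2O1 | intermediate
8 | (3Z,6Z)-nona-3,6-dien-1-ol | CC/C=C\C/C=C\CCO | starting material
9 | (3Z,6Z)-nona-3,6-dienal | CC/C=C\C/C=C\CC=O | intermediate
10 | aldol adduct: 7 with a 1-hydroxy-(3Z,6Z)-nona-3,6-dienyl group on C8, trans to O7 (carbinol epimers) | CC/C=C\C/C=C\CC(O)[C@@H]1[C@H]2OC(C)(C)O[C@@H](CCCC(=O)OC)[C@H]2OC1=O | intermediate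
11 | 2-acyl lactone: 7 with a (3Z,6Z)-nona-3,6-dienoyl group on C8, trans to O7 (C8 as in the target) | CC/C=C\C/C=C\CC(=O)[C@@H]1[C@H]2OC(C)(C)O[C@@H](CCCC(=O)OC)[C@H]2OC1=O | intermediate
12 | allyl acrylate (prop-2-enyl prop-2-enoate) | C=CC(=O)OCC=C | starting material
13 | ketyl-acrylate adduct: 11 with C12 as tertiary carbinol carrying CH2CH2CO2allyl, formed as samarium alkoxide/ester enolate and drawn neutral (not isolated) | CC/C=C\C/C=C\C[C@](O)(CCC(=O)OCC=C)[C@@H]1[C@H]2OC(C)(C)O[C@@H](CCCC(=O)OC)[C@H]2OC1=O | intermediate
14 | allyl β-keto ester: cyclopentanone with C9 ketone, C10 CO2allyl (epimers/enol), C12 OH and (2Z,5Z)-octa-2,5-dienyl, C8 on the dioxane, free 6-OH; C5–C8 and C12 as in the target | CC/C=C\C/C=C\C[C@]1(O)CC(C(=O)OCC=C)C(=O)[C@H]1[C@H]2OC(C)(C)O[C@@H](CCCC(=O)OC)[C@H]2O | intermediate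
15 | 6-O-acetate of 14 | CC/C=C\C/C=C\C[C@]1(O)CC(C(=O)OCC=C)C(=O)[C@H]1[C@H]2OC(C)(C)O[C@@H](CCCC(=O)OC)[C@H]2OC(C)=O | intermediate
16 | 10-chloro derivative of 15 (C10 epimers) | CC/C=C\C/C=C\C[C@]1(O)CC(Cl)(C(=O)OCC=C)C(=O)[C@H]1[C@H]2OC(C)(C)O[C@@H](CCCC(=O)OC)[C@H]2OC(C)=O | intermediate
17 | chloro-enone: 10-chloro-12-hydroxy-9-oxo ring of the target with 6-OAc and 5,7-O-isopropylidene | CC/C=C\C/C=C\C[C@]1(O)C=C(Cl)C(=O)[C@H]1[C@H]2OC(C)(C)O[C@@H](CCCC(=O)OC)[C@H]2OC(C)=O | intermediate
18 | 5,7-diol 6-acetate | CC/C=C\C/C=C\C[C@]1(O)C=C(Cl)C(=O)[C@H]1[C@@H](O)[C@H](OC(C)=O)[C@H](CCCC(=O)OC)O | intermediate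
19 | methyl (5S,6R,7R,8S,12R,14Z,17Z)-5,6,7-triacetoxy-10-chloro-12-hydroxy-9-oxoprosta-10,14,17-trien-1-oate (CNP0277476.1) | CC/C=C\C/C=C\C[C@]1(O)C=C(Cl)C(=O)[C@H]1[C@@H](OC(C)=O)[C@H](OC(C)=O)[C@H](CCCC(=O)OC)OC(C)=O | target

Total step count: 13. Longest linear sequence: 12 (steps 1–4 and 6–13; step 5 is a one-step branch).

Steps most likely to fail

Step 8 (Proposed new method). The samarium enolate may be protonated by the acidic 2-acyl lactone, may add to further acrylate, or the ketone may simply be reduced before C-acylation occurs; facial selectivity at C12 may also be lower than the chelate model predicts. The fallback sets out from 11 and returns at 14, making the two bonds in separate known operations. SmI2 with tert-butanol and methyl acrylate should give the standard ketyl–olefin coupling under the same chelate control, and the γ-hydroxy ester should lactonise to the bis-lactone F1. NaOMe in MeOH would then open the new γ-lactone and close the cyclopentanone by Dieckmann condensation onto the sugar lactone, giving the methyl β-keto ester F2. Selective transesterification of the β-keto ester with allyl alcohol (DMAP cat., toluene, reflux) should give 14.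

Step 11. The palladium enolate may undergo reductive elimination to the C-allylated chloro ketone or be protonated (for example by the 12-OH) instead of undergoing β-hydride elimination, and the C–Cl bond may be attacked by zerovalent palladium. The fallback sets out from 16 and returns at 17. Pd(PPh3)4 with HCO2H–Et3N should effect deallylation and decarboxylation to the 2-chloro ketone F3. Me3SiOTf–Et3N should form the silyl enol ether on the chlorine-bearing side and silylate the 12-OH, giving the bis(trimethylsilyl) compound F4. Saegusa–Ito oxidation with Pd(OAc)2 in MeCN, followed by aqueous citric acid work-up, should then give 17.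

Step 12 (with step 13). Once the 5- and 7-hydroxyls are free next to the chloro-enone, δ-lactonisation onto the C1 ester, acetyl migration and conjugate addition of the 7-OH can compete, and the pyridine of step 13 can induce loss of the 7-acetate. The fallback sets out from 15 and returns at 19; it places all acetates before the enone exists and unveils the enone last under neutral conditions. Camphorsulfonic acid in MeOH on 15 should give the diol β-keto ester F5, and Ac2O–pyridine the triacetate β-keto ester F6. N-chlorosuccinimide should give the 10-chloro triacetate F7, and the palladium-catalysed decarboxylation–dehydrogenation of step 11 then gives 19 directly.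

Further compounds

F1 | step 8 | bis-lactone: 11 with C12 incorporated in a new γ-lactone (O12–CO–C10H2–C11H2–C12) | CC/C=C\C/C=C\C[C@]1(CCC(=O)O1)[C@@H]3[C@H]2OC(C)(C)O[C@@H](CCCC(=O)OC)[C@H]2OC3=O
F2 | step 8 | methyl β-keto ester: methyl ester analogue of 14 | CC/C=C\C/C=C\C[C@]1(O)CC(C(=O)OC)C(=O)[C@H]1[C@H]2OC(C)(C)O[C@@H](CCCC(=O)OC)[C@H]2O
F3 | step 11 | 2-chloro ketone: 16 without the allyl ester group (C10 epimers) | CC/C=C\C/C=C\C[C@]1(O)CC(Cl)C(=O)[C@H]1[C@H]2OC(C)(C)O[C@@H](CCCC(=O)OC)[C@H]2OC(C)=O
F4 | step 11 | bis(trimethylsilyl) compound: C9 silyl enol ether (C9=C10) and 12-O-trimethylsilyl ether of F3 | CC/C=C\C/C=C\C[C@]1(O[Si](C)(C)C)CC(Cl)=C(O[Si](C)(C)C)[C@H]1[C@H]2OC(C)(C)O[C@@H](CCCC(=O)OC)[C@H]2OC(C)=O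
F5 | step 12 | diol β-keto ester: 15 without the isopropylidene group | CC/C=C\C/C=C\C[C@]1(O)CC(C(=O)OCC=C)C(=O)[C@H]1[C@@H](O)[C@H](OC(C)=O)[C@H](CCCC(=O)OC)O
F6 | step 12 | triacetate β-keto ester | CC/C=C\C/C=C\C[C@]1(O)CC(C(=O)OCC=C)C(=O)[C@H]1[C@@H](OC(C)=O)[C@H](OC(C)=O)[C@H](CCCC(=O)OC)OC(C)=O
F7 | step 12 | 10-chloro triacetate | CC/C=C\C/C=C\C[C@]1(O)CC(Cl)(C(=O)OCC=C)C(=O)[C@H]1[C@@H](OC(C)=O)[C@H](OC(C)=O)[C@H](CCCC(=O)OC)OC(C)=O
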